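The ratio I watched was partner charged to substrate charged, held against the 2 equivalents that the double product takes.

common to all: substrate 0.50 M

| charge | coupling partner | remark | time |
|---|---|---|---|
| delta | 0.50 M | run made earlier |  |
| gamma | 0.84 M | run made earlier |  |
| epsilon | 2.2 M | run made earlier |  |
| autumn | 1.50 M |  | 3.0 h |
| dawn | 2.00 M |  | 3.0 h |
| dusk | 0.400 M |  | 3.0 h |

| run | time / min | tris adduct / % | single product / % | substrate / % |
|---|---|---|---|---|
| delta | 8.00 | 1 | 27 | 46 |
| delta | 25.0 | 2 | 27 | 39 |
| delta | 40.0 | 1 | 33 | 38 |
| delta | 60.0 | 0 | 30 | 37 |
| delta | 90.0 | 1 | 26 | 36 |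
| gamma | 8.00 | 0 | 26 | 22 |
| gamma | 15.0 | 0 | 19 | 21 |
| gamma | 25.0 | 4 | 19 | 17 |
| gamma | 50.0 | 2 | 14 | 13 |
| gamma | 90.0 | 0 | 14 | 12 |
| epsilon | 8.00 | 8 | 1 | 0 |
| epsilon | 25.0 | 9 | 0 | 0 |
| epsilon | 40.0 | 6 | 0 | 1 |
| epsilon | 60.0 | 9 | 0 | 0 |
| epsilon | 90.0 | 7 | 1 | 1 |

(each reading ± 1.5 percentage points)

- the analysis behind the earlier runs scatters by 1.5 percentage points, standard deviation

* which of these holds the largest part of the substrate at the end of autumn (double product / substrate / single product / tris adduct)
* which of these holds the largest part of the substrate at the end of dawn (double product / substrate / single product / tris adduct)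
* which of these holds the largest part of the substrate at the end of dusk (double product / substrate / single product / tris adduct)
* tris adduct at the end of autumn, in percent of the substrate charged

The earlier runs show what that ratio does. In the gamma run, with double product taken as the remainder, the last reading accounts for 0.810 M of partner against 0.84 M charged, so I read the partner there as the limiting reagent.

I ran autumn in slow motion. In the first instants substrate meets partner at 3.00 equivalents. The epsilon run showed substrate at 0 % and single product at 1 % by its first reading at 8.00 min, so I expected this stage to be over early in the 3.0 h. For the middle I expected single product to become double product as the partner fell. For the end of autumn I reckoned 0.500 M of spare partner, the charge minus what the double product takes.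

What matters then is tris adduct. In epsilon it averaged 7.80 % and showed no climb between 8.00 min and 90.0 min, so I read it as a level and not a clock. I took the tris level, the fraction of substrate in tris adduct per molar of spare partner, as a reading from epsilon, taking the partner inside the tris adduct off the spare: 0.0672 M⁻¹.

For autumn the first round gives 3.36 %. Putting that back, since tris adduct takes partner from the spare, gives 3.25 %.

The forecast said double product for autumn, double product for dawn, substrate for dusk, and 4 % of tris adduct in autumn, somewhat above my figure. Its ground for tris adduct was this: “That suggests a fast equilibrium or a branch scaling with free partner, not a slow drain.”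

    coupling partner + double product ⇌ tris adduct + by-product (K = 0.460, k = 0.740 M⁻¹ min⁻¹)
    substrate + coupling partner → single product + by-product (k = 2.30 M⁻¹ min⁻¹)
    coupling partner + single product → double product + by-product (k = 3.40 M⁻¹ min⁻¹)
    coupling partner + single product → over-reaction product (k = 0.250 M⁻¹ min⁻¹)
    coupling partner ⇌ dormant form (K = 7.20, k = 0.340 min⁻¹)

Autumn gave double product at 90.6 % and tris adduct at 2.53 %; dawn gave double product and dusk substrate at 45.7 %, so the forecast held on each count. In autumn, counted on the turnover up to 3.0 h, the substrate step was half done by 0.241 min and the slide of partner into dormant form by 0.678 min. Tris adduct in autumn stood at 2.53 % at 1.50 h and at 2.53 % at 30.0 h. Autumn's tris level came to 0.0520 M⁻¹, and dawn, with 1.00 M spare by the same subtraction and 4.88 % of tris adduct, came to 0.0500 M⁻¹.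

(The numbers in the tables are calculated for an exercise; noise was put on by code.)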